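**Plan**

- Ring A is a hexasubstituted 1,3,5-trioxygenated benzene with three different oxygens. Counted from the methoxy carbon, carbon 1 bears OMe, carbon 2 methyl, carbon 3 OH, carbon 4 acetyl, carbon 5 OH and carbon 6 the CH2 bridge to ring B. The three oxygens map onto a cyclobutenone enol ether, a ketene carbonyl and a silyl ynol ether.
- The retrosynthesis therefore cuts the ring A bonds between carbons 3 and 4, 5 and 6, and 2 and 3. This leaves a 3-methoxy-4-methylcyclobutenone that already carries ring B through the bridge carbon, and a silyl ynol ether that carries the acetyl as a dioxolane.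
- The cyclobutenone is cut into methylketene and a methyl ynol ether, and the ynol ether at its benzylic carbon–alkyne bond. Ring B is not built: it comes from 2,6-dihydroxy-4-methoxyacetophenone by formylation, C-prenylation and acetal protection.
- Forward order: ring B elaboration, ynol ether, four-membered ring, ring A by benzannulation, then desilylation and one acid deprotection.
- The target has no stereocentre; the racemic centre of the cyclobutenone disappears when ring A becomes aromatic.

Key step: step 11

Remark on the chemistry: the acetyl group of ring A is carried through the key step as a 2-methyl-1,3-dioxolan-2-yl group on the alkyne, because a late Friedel–Crafts acetylation would meet an acid-sensitive prenyl group and two acetal ethers.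

**Route**

Step 1
Reactants: 1 1-(2,6-dihydroxy-4-methoxyphenyl)ethan-1-one
Product: 3 3-acetyl-2,4-dihydroxy-6-methoxybenzaldehyde, via aryliminium chloride 2 (not isolated)
Conditions: POCl3, DMF, EtOAc, 0 °C → rt; then H2O, 60 °C
Reagents that add atoms: N,N-dimethylformamide, CN(C)C=O; water, O
Why: Vilsmeier–Haack formylation; the two free ring carbons of 1 are equivalent and strongly activated by three oxygens, and the first formyl group deactivates the ring against a second attack.

Step 2
Reactants: 3 3-acetyl-2,4-dihydroxy-6-methoxybenzaldehyde; 4 1-bromo-3-methylbut-2-ene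
Product: 5 3-acetyl-2,4-dihydroxy-6-methoxy-5-(3-methylbut-2-en-1-yl)benzaldehyde
Conditions: DBU, THF, 0 °C → rt
Reagents that add atoms: none
Why: C-alkylation of an acylphloroglucinol phenoxide with an allylic bromide; only one ring carbon is free and both hydroxyls are hydrogen-bonded to carbonyl groups, which should hold back O-alkylation.

Step 3
Reactants: 5 3-acetyl-2,4-dihydroxy-6-methoxy-5-(3-methylbut-2-en-1-yl)benzaldehyde
Product: 6 3-acetyl-6-methoxy-2,4-bis(methoxymethoxy)-5-(3-methylbut-2-en-1-yl)benzaldehyde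
Conditions: MOMCl, i-Pr2NEt, CH2Cl2, 0 → 40 °C
Reagents that add atoms: chloromethyl methyl ether, COCCl
Why: Williamson-type acetal protection of both acidic, carbonyl-flanked phenols with a highly reactive α-chloro ether, so that no phenol is left to trap ketenes later.

Step 4
Reactants: 6 3-acetyl-6-methoxy-2,4-bis(methoxymethoxy)-5-(3-methylbut-2-en-1-yl)benzaldehyde
Product: 7 1-[3-(hydroxymethyl)-4-methoxy-2,6-bis(methoxymethoxy)-5-(3-methylbut-2-en-1-yl)phenyl]ethan-1-one
Conditions: NaBH4, MeOH–THF, −30 → 0 °C
Reagents that add atoms: none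
Why: Chemoselective borohydride reduction; the aldehyde is far more electrophilic than the twisted aryl methyl ketone flanked by two ortho acetal ethers, so low temperature should leave the acetyl untouched.

Step 5
Reactants: 7 1-[3-(hydroxymethyl)-4-methoxy-2,6-bis(methoxymethoxy)-5-(3-methylbut-2-en-1-yl)phenyl]ethan-1-one
Product: 8 1-[3-(bromomethyl)-4-methoxy-2,6-bis(methoxymethoxy)-5-(3-methylbut-2-en-1-yl)phenyl]ethan-1-one
Conditions: CBr4, PPh3, CH2Cl2, −20 → 0 °C; used at once
Reagents that add atoms: tetrabromomethane, BrC(Br)(Br)Br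
Why: Appel bromination of a primary benzylic alcohol under neutral conditions, which spares the acetals and the prenyl alkene.

Step 6
Reactants: 9 2-chloro-1,1-dimethoxyethane
Product: 11 methoxyethyne, via sodium methoxyethynide 10 (not isolated)
Conditions: NaNH2 (3 equiv), liq. NH3, −33 °C; then cold aq. NaCl; distilled into THF at −78 °C
Reagents that add atoms: none
Why: Twofold amide-induced elimination (methanol, then HCl) of a chloroacetal, the established preparation of alkoxyacetylenes; the product is held as its acetylide until the quench.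

Step 7
Reactants: 8 1-[3-(bromomethyl)-4-methoxy-2,6-bis(methoxymethoxy)-5-(3-methylbut-2-en-1-yl)phenyl]ethan-1-one; 11 methoxyethyne
Product: 14 1-[4-methoxy-3-(3-methoxyprop-2-yn-1-yl)-2,6-bis(methoxymethoxy)-5-(3-methylbut-2-en-1-yl)phenyl]ethan-1-one, via lithium methoxyethynide 12 (not isolated), via chloro(methoxyethynyl)zinc 13 (not isolated)
Conditions: 11, n-BuLi, THF, −78 °C; ZnCl2, −78 → 0 °C; then 8, PdCl2(DPEphos) (5 mol %; DPEphos = bis[2-(diphenylphosphanyl)phenyl] ether), 0 °C → rt
Reagents that add atoms: none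
Why: Negishi coupling of a benzylic bromide with an alkynylzinc (oxidative addition to zerovalent palladium, transmetallation, reductive elimination); the zinc acetylide is too weakly basic and nucleophilic to enolise or attack the hindered aryl ketone, which a lithium acetylide might do.

Step 8
Reactants: 14 1-[4-methoxy-3-(3-methoxyprop-2-yn-1-yl)-2,6-bis(methoxymethoxy)-5-(3-methylbut-2-en-1-yl)phenyl]ethan-1-one; 15 propanoyl chloride
Product: 17 2-{[3-acetyl-6-methoxy-2,4-bis(methoxymethoxy)-5-(3-methylbut-2-en-1-yl)phenyl]methyl}-3-methoxy-4-methylcyclobut-2-en-1-one (racemic), via methylketene 16 (not isolated)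
Conditions: Et3N, CH2Cl2, 0 °C → rt, slow addition of 15 (excess)
Reagents that add atoms: none
Why: [2+2] cycloaddition of an in situ ketene with an alkoxyalkyne; the ketene carbonyl carbon bonds to the nucleophilic benzyl-bearing alkyne carbon, which places methoxy at ring carbon 3 and methyl at ring carbon 4, and the new stereocentre at carbon 4 forms without control because it is erased in step 11.

Step 9
Reactants: 18 but-3-yn-2-one
Product: 19 2-ethynyl-2-methyl-1,3-dioxolane
Conditions: Me3SiOCH2CH2OSiMe3, Me3SiOTf (cat.), CH2Cl2, −78 → −20 °C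
Reagents that add atoms: 1,2-bis(trimethylsilyloxy)ethane, C[Si](C)(C)OCCO[Si](C)(C)C
Why: Noyori acetalisation under aprotic conditions, which should avoid conjugate addition to the ynone.

Step 10
Reactants: 19 2-ethynyl-2-methyl-1,3-dioxolane
Product: 22 2-methyl-2-{[tri(propan-2-yl)silyl]oxyethynyl}-1,3-dioxolane, via lithium dioxolanylethynide 20 (not isolated), via lithium ynolate 21 (not isolated)
Conditions: LiN(SiMe3)2, THF, −78 °C; t-BuOOLi (from t-BuOOH and LiN(SiMe3)2), −78 → 0 °C; i-Pr3SiOTf, −78 °C
Reagents that add atoms: tert-butyl hydroperoxide, CC(C)(C)OO; triisopropylsilyl trifluoromethanesulfonate, CC(C)[Si](OS(=O)(=O)C(F)(F)F)(C(C)C)C(C)C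
Why: Julia-type oxidation of a lithium acetylide by lithium tert-butyl peroxide gives the ynolate, which the bulky silyl triflate traps on oxygen, the general route from terminal alkynes to silyl ynol ethers.

Step 11
Reactants: 17 2-{[3-acetyl-6-methoxy-2,4-bis(methoxymethoxy)-5-(3-methylbut-2-en-1-yl)phenyl]methyl}-3-methoxy-4-methylcyclobut-2-en-1-one; 22 2-methyl-2-{[tri(propan-2-yl)silyl]oxyethynyl}-1,3-dioxolane
Product: 27 1-[3-({4-hydroxy-6-methoxy-5-methyl-3-(2-methyl-1,3-dioxolan-2-yl)-2-[tri(propan-2-yl)silyloxy]phenyl}methyl)-4-methoxy-2,6-bis(methoxymethoxy)-5-(3-methylbut-2-en-1-yl)phenyl]ethan-1-one, via vinylketene 23 (not isolated), via vinylcyclobutenone 24 (not isolated), via dienylketene 25 (not isolated), via cyclohexadienone 26 (not isolated)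
Conditions: 22 (1.5–2 equiv), toluene, 80 → 110 °C, sealed tube, argon
Reagents that add atoms: none
Why: Heating should open 17 by a conrotatory four-electron electrocyclic reaction (methyl turning outward) to vinylketene 23, whose ketene C=C adds ynol ether 22 in a [2+2] cycloaddition that joins the ketal-bearing alkyne carbon to the ketene carbonyl carbon (the ring A bond between carbons 3 and 4) and the silyloxy carbon to the ketene α-carbon (the bond between carbons 5 and 6) to give 24. A second four-electron opening gives dienylketene 25, and ring A closes by a thermally allowed disrotatory six-electron electrocyclization that forms the bond between carbons 2 and 3, after which dienone 26 tautomerises to phenol 27. The closest known reaction type is the Danheiser benzannulation of cyclobutenones with trialkylsilyloxyalkynes, which gives resorcinol monosilyl ethers in the same way. No stereocentre is created, and the racemic centre of 17 is lost on aromatisation. The step needs regioselective ketene–alkyne addition, which the polarisation of the ynol ether (nucleophilic carbon β to oxygen) against the electrophilic ketene carbonyl carbon secures, so that the ketene oxygen becomes the free hydroxyl at carbon 3, the silyl ether sits at carbon 5 and the enol ether methoxy at carbon 1. It also needs the ketenes to survive until the alkyne reaches them, which is why ring B carries no free phenol and only a hindered acetyl and a prenyl group, both poor ketenophiles.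

Step 12
Reactants: 27 1-[3-({4-hydroxy-6-methoxy-5-methyl-3-(2-methyl-1,3-dioxolan-2-yl)-2-[tri(propan-2-yl)silyloxy]phenyl}methyl)-4-methoxy-2,6-bis(methoxymethoxy)-5-(3-methylbut-2-en-1-yl)phenyl]ethan-1-one
Product: 28 1-[3-{[2,4-dihydroxy-6-methoxy-5-methyl-3-(2-methyl-1,3-dioxolan-2-yl)phenyl]methyl}-4-methoxy-2,6-bis(methoxymethoxy)-5-(3-methylbut-2-en-1-yl)phenyl]ethan-1-one
Conditions: Bu4NF, AcOH, THF, 0 °C
Reagents that add atoms: none
Why: Fluoride cleavage of an aryl silyl ether, buffered with acetic acid so that the electron-rich phenoxide is not left in basic solution; any ketal lost here converges in step 13.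

Step 13
Reactants: 28 1-[3-{[2,4-dihydroxy-6-methoxy-5-methyl-3-(2-methyl-1,3-dioxolan-2-yl)phenyl]methyl}-4-methoxy-2,6-bis(methoxymethoxy)-5-(3-methylbut-2-en-1-yl)phenyl]ethan-1-one
Product: 29 1-[3-[(3-acetyl-2,4-dihydroxy-6-methoxy-5-methylphenyl)methyl]-2,6-dihydroxy-4-methoxy-5-(3-methylbut-2-en-1-yl)phenyl]ethan-1-one (Mallotojaponin B)
Conditions: 3 M aq. HCl, MeOH, rt
Reagents that add atoms: water, O
Why: Acid-catalysed acetal cleavage removes both methoxymethyl ethers and the dioxolane in one operation; the phenols next to the prenyl group become hydrogen-bonded to the acetyl carbonyl, which should keep chroman formation slow in dilute acid at room temperature.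

**Compound list**

1 | 1-(2,6-dihydroxy-4-methoxyphenyl)ethan-1-one | COc1cc(O)c(C(C)=O)c(O)c1 | starting material
2 | [(3-acetyl-2,4-dihydroxy-6-methoxyphenyl)methylidene]dimethylammonium chloride (formed in situ) | COc1cc(O)c(C(C)=O)c(O)c1C=[N+](C)C.[Cl-] | intermediate
3 | 3-acetyl-2,4-dihydroxy-6-methoxybenzaldehyde | COc1cc(O)c(C(C)=O)c(O)c1C=O | intermediate
4 | 1-bromo-3-methylbut-2-ene | CC(C)=CCBr | starting material
5 | 3-acetyl-2,4-dihydroxy-6-methoxy-5-(3-methylbut-2-en-1-yl)benzaldehyde | COc1c(CC=C(C)C)c(O)c(C(C)=O)c(O)c1C=O | intermediate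
6 | 3-acetyl-6-methoxy-2,4-bis(methoxymethoxy)-5-(3-methylbut-2-en-1-yl)benzaldehyde | COCOc1c(C=O)c(OC)c(CC=C(C)C)c(OCOC)c1C(C)=O | intermediate
7 | 1-[3-(hydroxymethyl)-4-methoxy-2,6-bis(methoxymethoxy)-5-(3-methylbut-2-en-1-yl)phenyl]ethan-1-one | COCOc1c(CO)c(OC)c(CC=C(C)C)c(OCOC)c1C(C)=O | intermediate
8 | 1-[3-(bromomethyl)-4-methoxy-2,6-bis(methoxymethoxy)-5-(3-methylbut-2-en-1-yl)phenyl]ethan-1-one | COCOc1c(CBr)c(OC)c(CC=C(C)C)c(OCOC)c1C(C)=O | intermediate
9 | 2-chloro-1,1-dimethoxyethane (chloroacetaldehyde dimethyl acetal) | COC(CCl)OC | starting material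
10 | sodium methoxyethynide (formed in situ) | [Na+].[C-]#COC | intermediate
11 | methoxyethyne | C#COC | intermediate
12 | lithium methoxyethynide (formed in situ) | [Li]C#COC | intermediate
13 | chloro(methoxyethynyl)zinc (formed in situ) | Cl[Zn]C#COC | intermediate
14 | 1-[4-methoxy-3-(3-methoxyprop-2-yn-1-yl)-2,6-bis(methoxymethoxy)-5-(3-methylbut-2-en-1-yl)phenyl]ethan-1-one | COC#CCc1c(OCOC)c(C(C)=O)c(OCOC)c(CC=C(C)C)c1OC | intermediate
15 | propanoyl chloride | CCC(Cl)=O | starting material
16 | prop-1-en-1-one (methylketene, formed in situ) | CC=C=O | intermediate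
17 | 2-{[3-acetyl-6-methoxy-2,4-bis(methoxymethoxy)-5-(3-methylbut-2-en-1-yl)phenyl]methyl}-3-methoxy-4-methylcyclobut-2-en-1-one, racemic | CC1C(=O)C(Cc2c(OCOC)c(C(C)=O)c(OCOC)c(CC=C(C)C)c2OC)=C1OC | intermediate
18 | but-3-yn-2-one | CC(=O)C#C | starting material
19 | 2-ethynyl-2-methyl-1,3-dioxolane | CC1(C#C)OCCO1 | intermediate
20 | lithium (2-methyl-1,3-dioxolan-2-yl)ethynide (formed in situ) | [Li]C#CC1(C)OCCO1 | intermediate
21 | lithium 2-(2-methyl-1,3-dioxolan-2-yl)ethynolate (formed in situ) | [Li+].[O-]C#CC1(C)OCCO1 | intermediate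
22 | 2-methyl-2-{[tri(propan-2-yl)silyl]oxyethynyl}-1,3-dioxolane | CC1(C#CO[Si](C(C)C)(C(C)C)C(C)C)OCCO1 | intermediate
23 | vinylketene from ring opening of 17: 2-(ring B benzyl)-3-methoxypenta-1,3-dien-1-one, methyl cis to methoxy (formed in situ) | C/C=C(\OC)C(Cc1c(OCOC)c(C(C)=O)c(OCOC)c(CC=C(C)C)c1OC)=C=O | intermediate
24 | 4-(ring B benzyl)-4-(1-methoxyprop-1-en-1-yl)-2-(2-methyl-1,3-dioxolan-2-yl)-3-[tri(propan-2-yl)silyloxy]cyclobut-2-en-1-one, racemic (formed in situ) | O=C1C(C2(C)OCCO2)=C(O[Si](C(C)C)(C(C)C)C(C)C)C1(Cc3c(OCOC)c(C(C)=O)c(OCOC)c(CC=C(C)C)c3OC)/C(OC)=C/C | intermediate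
25 | dienylketene from ring opening of 24: 4-(ring B benzyl)-5-methoxy-2-(2-methyl-1,3-dioxolan-2-yl)-3-[tri(propan-2-yl)silyloxy]hepta-1,3,5-trien-1-one, ketene carbon cis to the methoxypropenyl group (formed in situ) | O=C=C(C1(C)OCCO1)/C(O[Si](C(C)C)(C(C)C)C(C)C)=C(Cc1c(OCOC)c(C(C)=O)c(OCOC)c(CC=C(C)C)c1OC)\C(OC)=C\C | intermediate
26 | 4-(ring B benzyl)-5-methoxy-6-methyl-2-(2-methyl-1,3-dioxolan-2-yl)-3-[tri(propan-2-yl)silyloxy]cyclohexa-2,4-dien-1-one, racemic (formed in situ) | O=C1C(C2(C)OCCO2)=C(O[Si](C(C)C)(C(C)C)C(C)C)C(Cc3c(OCOC)c(C(C)=O)c(OCOC)c(CC=C(C)C)c3OC)=C(OC)C1C | intermediate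
27 | 1-[3-({4-hydroxy-6-methoxy-5-methyl-3-(2-methyl-1,3-dioxolan-2-yl)-2-[tri(propan-2-yl)silyloxy]phenyl}methyl)-4-methoxy-2,6-bis(methoxymethoxy)-5-(3-methylbut-2-en-1-yl)phenyl]ethan-1-one | COc1c(C)c(O)c(C2(C)OCCO2)c(O[Si](C(C)C)(C(C)C)C(C)C)c1Cc3c(OCOC)c(C(C)=O)c(OCOC)c(CC=C(C)C)c3OC | intermediate
28 | 1-[3-{[2,4-dihydroxy-6-methoxy-5-methyl-3-(2-methyl-1,3-dioxolan-2-yl)phenyl]methyl}-4-methoxy-2,6-bis(methoxymethoxy)-5-(3-methylbut-2-en-1-yl)phenyl]ethan-1-one | COc1c(C)c(O)c(C2(C)OCCO2)c(O)c1Cc3c(OCOC)c(C(C)=O)c(OCOC)c(CC=C(C)C)c3OC | intermediate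
29 | Mallotojaponin B, 1-[3-[(3-acetyl-2,4-dihydroxy-6-methoxy-5-methylphenyl)methyl]-2,6-dihydroxy-4-methoxy-5-(3-methylbut-2-en-1-yl)phenyl]ethan-1-one | COc1c(C)c(O)c(C(C)=O)c(O)c1Cc1c(O)c(C(C)=O)c(O)c(CC=C(C)C)c1OC | target

("Ring B benzyl" in 23–26 stands for the [3-acetyl-6-methoxy-2,4-bis(methoxymethoxy)-5-(3-methylbut-2-en-1-yl)phenyl]methyl group.)

**Count and risks**

Total step count: 13. Longest linear sequence: 10 steps (steps 1–5, 7, 8, 11, 12, 13).

Steps most likely to fail:

1. Step 11. The vinylogous-ester stabilisation of the 3-methoxycyclobutenone may hold back the first ring opening until temperatures at which the silyl ynol ether oligomerises, and the crowded ketene–alkyne addition may be outrun by dimerisation of the vinylketene. The fallback gives up the annulation and forms the methylene bridge by C-benzylation of a preformed ring A. It sets out from bromide 8 and starting material 1. C-Methylation of 1 (MeI, NaOMe, MeOH) should give 1-(2,6-dihydroxy-4-methoxy-3-methylphenyl)ethan-1-one F1, whose single free ring carbon is alkylated by 8 under the DBU/THF conditions of step 2. This should give 1-[3-[(3-acetyl-2,4-dihydroxy-6-methoxy-5-methylphenyl)methyl]-4-methoxy-2,6-bis(methoxymethoxy)-5-(3-methylbut-2-en-1-yl)phenyl]ethan-1-one F2. Treatment with HCl in methanol as in step 13 brings the fallback back to the route at 29.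

2. Step 7. The electron-rich benzylic bromide may ionise (with participation of the ortho acetal oxygen) or homocouple before it is intercepted, and the ynol ether may hydrate during a slow coupling. The fallback reverses the polarity and joins ring B to a finished four-membered ring. It sets out from 8 and 11. Cycloaddition of 11 with methylketene 16 (from 15 and Et3N) should give 3-methoxy-4-methylcyclobut-2-en-1-one F3, and α-iodination (iodine, pyridine, CH2Cl2) should give 2-iodo-3-methoxy-4-methylcyclobut-2-en-1-one F4. Zinc insertion into 8 (zinc dust, LiCl, THF, 0 °C) should give {[3-acetyl-6-methoxy-2,4-bis(methoxymethoxy)-5-(3-methylbut-2-en-1-yl)phenyl]methyl}zinc bromide F5, a reagent that tolerates the ketone. Negishi coupling of F5 with F4 (Pd(PPh3)4, THF) comes back to the route at 17 and bypasses 14.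

3. Step 8. Methylketene may dimerise faster than it is captured, and the ammonium salt may hydrate the ynol ether. The fallback uses a halogenated ketene that is more electrophilic, followed by reductive dehalogenation. It sets out from 14. 2-Chloropropanoyl chloride and Et3N should give 2-chloroprop-1-en-1-one F6 (chloro(methyl)ketene, not isolated), which adds to 14 with the same regiochemistry to give 2-{[3-acetyl-6-methoxy-2,4-bis(methoxymethoxy)-5-(3-methylbut-2-en-1-yl)phenyl]methyl}-4-chloro-3-methoxy-4-methylcyclobut-2-en-1-one F7. Zinc dust with acetic acid and TMEDA in ethanol removes the chlorine and comes back to the route at 17.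

**Further compounds**

F1 | step 11 | 1-(2,6-dihydroxy-4-methoxy-3-methylphenyl)ethan-1-one | COc1cc(O)c(C(C)=O)c(O)c1C
F2 | step 11 | 1-[3-[(3-acetyl-2,4-dihydroxy-6-methoxy-5-methylphenyl)methyl]-4-methoxy-2,6-bis(methoxymethoxy)-5-(3-methylbut-2-en-1-yl)phenyl]ethan-1-one | COc1c(C)c(O)c(C(C)=O)c(O)c1Cc1c(OCOC)c(C(C)=O)c(OCOC)c(CC=C(C)C)c1OC
F3 | step 7 | 3-methoxy-4-methylcyclobut-2-en-1-one, racemic | CC1C(=O)C=C1OC
F4 | step 7 | 2-iodo-3-methoxy-4-methylcyclobut-2-en-1-one, racemic | CC1C(=O)C(I)=C1OC
F5 | step 7 | {[3-acetyl-6-methoxy-2,4-bis(methoxymethoxy)-5-(3-methylbut-2-en-1-yl)phenyl]methyl}zinc bromide | Br[Zn]Cc1c(OCOC)c(C(C)=O)c(OCOC)c(CC=C(C)C)c1OC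
F6 | step 8 | 2-chloroprop-1-en-1-one (chloro(methyl)ketene) | CC(Cl)=C=O
F7 | step 8 | 2-{[3-acetyl-6-methoxy-2,4-bis(methoxymethoxy)-5-(3-methylbut-2-en-1-yl)phenyl]methyl}-4-chloro-3-methoxy-4-methylcyclobut-2-en-1-one, racemic | COC1=C(Cc2c(OCOC)c(C(C)=O)c(OCOC)c(CC=C(C)C)c2OC)C(=O)C1(C)Cl
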